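The runs stem from a simulated flask from invented constants; noise was put on by code.

Follow what is left.

| flask | starting material | partner | time |
|---|---|---|---|
| green | 0.500 M | 0.600 M |  |
| teal | 0.250 M | 0.600 M |  |
| blue | 0.500 M | 0.900 M |  |
| violet | 0.250 M | 0.300 M | 11 min |

- green run (time / min: [product] / M): 2.2: 0.139; 4.4: 0.187; 6.6: 0.198; 8.8: 0.217; 11: 0.228
- teal run (time / min: [product] / M): 2.2: 0.074; 4.4: 0.103; 6.6: 0.118; 8.8: 0.114; 11: 0.135
- blue run (time / min: [product] / M): 2.2: 0.211; 4.4: 0.266; 6.6: 0.289; 8.8: 0.297; 11: 0.292

(readings scatter by 0.005 M)

- order of the initial rate in [partner], near the charge of the green run, the rate being that where two percent of its starting material are product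
- order of the initial rate in [starting material], near the charge of the green run, the rate being that where two percent of its starting material are product (one fixed amount of product, the same in the runs compared)
- product in the violet run at 11 min, as a share of the starting material charged

- Overall: starting material + partner -> product.
- Constant volume, constant temperature.
- A reading of a species includes what of it is bound.
- "The second partner" is partner.
- An order is taken over about fifteen percent of the charge, up and down.

1. My reading: the curves flatten below full conversion, and I take that as starting material leaving by two exits, one to product and one elsewhere. Treat the partner as roughly constant (pseudo-first-order). The fraction left then falls as exp(−k_T·t), where k_T is the total exit constant. In the green run, the gap to the last reading gives k_T = 0.428 min⁻¹, and the last reading as a share of the charge, which I take as the selectivity, is 45.6 %.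

2. Split k_T by that share. The product constant is k_P = 0.195 min⁻¹. The leak constant k_L, the part of k_T that makes no product, is 0.233 min⁻¹.

3. The blue run reads k_P = 0.340 min⁻¹, so my order in partner is 1.37. The teal run, with half the starting material, reads k_P = 0.195 min⁻¹, so my order in starting material is about 1. The leak reads 0.242 min⁻¹ in blue and 0.166 min⁻¹ in teal, which is noisy. I carry the green value.

4. Teal is the violet run's neighbour: same starting material, but violet has half the partner. Teal's last reading is 54.0 % of its charge. Violet's k_P drops to 0.0752 min⁻¹, well below teal's, while I hold k_L fixed. So violet's selectivity falls to 24.4 %. With 3.38 % left at 11 min, I commit to 23.6 %.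

5. The forecast gives 1.4 in partner, 0.95 in starting material, and 31 % for violet, which is higher than my figure. It holds that “this looks like a reversible reaction”.

6. The flask gives orders of 1.5 and 1.0, and 24.1 % for the violet run, 6.9 percentage points below the forecast.

    starting material + 2 partner → product + partner (1.728 M⁻² min⁻¹)
    starting material → decomposed substrate (0.1902 min⁻¹)
    2 partner ⇌ idle reagent dimer, settled at all times (0.9600 M⁻¹)

Here starting material also goes to decomposed substrate by a step without partner. Read through k_L, with my estimate of 3.38 % left, the violet share means k_P = 0.0774 min⁻¹. In the teal run, product reaches a quarter of the charge at 1.69 min. There, k_L plus the green k_P leaves 48.5 % of the starting material and reckons 23.5 % as product.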